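## Retrosynthetic overview

1. Target 22 ⇐ lactol oxidation and double α-methylenation of the lactol/aldehyde obtained by ozonolysis of two allyl groups (γ-lactone closed last, on the C8 hydroxyl); oxirane ⇐ CH2 transfer to the C1 aldehyde.
2. Key step: cyclohexane 16 with the C10 quaternary centre ⇐ stereospecific Lewis-acid ring contraction (1,2-shift of C5 from C1 to C10) of cycloheptene oxide 15.
3. Cycloheptene 13 (C8–OH and C9–OAng trans) ⇐ rhodium-catalysed anti-SN2' opening of oxabicycle 12 by angelic acid (new reaction).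
4. 12 ⇐ β-face bis-allylation, reduction and acylation of ketone 4 ⇐ 3-methylfuran + tetrabromoacetone (oxyallyl cycloaddition); the oxygen bridge fixes the all-cis C5–C8 array.
5. Ring order: oxa-bridged seven-membered carbocycle → cycloheptene (bridge opened) → cyclohexane (ring contraction) → oxirane → γ-lactone.

Labels: C1–C15 are the elemanolide positions of the target (C10 quaternary, C14 its methyl, C1/C2 oxirane, C4(=C3)–C15 acrolein on C5, C11(=C13)–C12 lactone on C7/C8). In oxabicycles 3–12 the bridgeheads are C8 and C1, the etheno bridge is C9=C10 and the three-carbon bridge is C7–C6–C5. β is the face of the C8–O bond, α the opposite face. Ang = angeloyl, (Z)-2-methylbut-2-enoyl.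

Assumption: 3–14 are racemates; their SMILES show the enantiomer that is epoxidised in step 7, a kinetic resolution that delivers the single enantiomer (yield there at most 50 %).

## Route

Step 1
Reactants: 1 3-methylfuran; 2 1,1,3,3-tetrabromoacetone
Product: 4 rac-6-methyl-8-oxabicyclo[3.2.1]oct-6-en-3-one, via dibromo cycloadduct 3 (not isolated)
Conditions: Zn/Ag couple, THF, −10 °C to rt; then Zn/Cu couple, NH4Cl, MeOH, −78 °C to rt
Reagents that add atoms: none
Why: Noyori–Hoffmann (4+3) cycloaddition of the zinc oxyallyl cation from 2 with furan 1, then reductive debromination; the two bridgehead centres (future C1 and C8) are formed cis, as a racemate.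

Step 2
Reactants: 4 rac-6-methyl-8-oxabicyclo[3.2.1]oct-6-en-3-one; 5 allyl bromide
Product: 8 rac-2β,4β-diallyl-6-methyl-8-oxabicyclo[3.2.1]oct-6-en-3-one, via 2β-allyl ketone 6 (not isolated), via 4β-allyl ketone 7 (not isolated)
Conditions: LiN(iPr)2 (1.05 equiv), THF/DMPU, −78 °C; 5 (1.1 equiv); then LiN(iPr)2 (1.1 equiv), −78 °C; allyl bromide (1.3 equiv), −78 to −30 °C; cold NH4Cl quench
Reagents that add atoms: allyl bromide (second equivalent of 5), C=CCBr
Why: Two successive kinetic lithium enolate alkylations, each consuming one molecule of allyl bromide; the first gives the regioisomers 6 and 7, which both converge on 8 because the second deprotonation takes the remaining α-CH2. Each allyl group enters from the face away from the etheno bridge (axial, β, cis to the oxygen bridge, as in 2β-substituted tropinones), which sets C5 and C7.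

Step 3
Reactants: 8 rac-2β,4β-diallyl-6-methyl-8-oxabicyclo[3.2.1]oct-6-en-3-one
Product: 9 rac-2β,4β-diallyl-6-methyl-8-oxabicyclo[3.2.1]oct-6-en-3β-ol
Conditions: NaBH4, MeOH, −40 °C
Reagents that add atoms: none
Why: Hydride reduction; the two axial allyl groups block the β-face, so hydride comes from the etheno side and gives the 3β (equatorial) alcohol, i.e. C6–OH cis to both allyl groups and to the bridge.

Step 4
Reactants: 9 rac-2β,4β-diallyl-6-methyl-8-oxabicyclo[3.2.1]oct-6-en-3β-ol; 10 angelic acid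
Product: 12 rac-2β,4β-diallyl-6-methyl-8-oxabicyclo[3.2.1]oct-6-en-3β-yl angelate, via mixed anhydride 11 (not isolated)
Conditions: 10, 2,4,6-Cl3C6H2COCl, Et3N, toluene, rt; then 9, DMAP, 50 °C
Reagents that add atoms: none
Why: Yamaguchi esterification through the mixed anhydride, run below 60 °C so that the (Z)-angelate does not isomerise to the tiglate.

Step 5
Reactants: 12 rac-2β,4β-diallyl-6-methyl-8-oxabicyclo[3.2.1]oct-6-en-3β-yl angelate; 10 angelic acid
Product: 13 rac-(1α,4β,5β,6β,7β)-4,6-diallyl-7-hydroxy-2-methylcyclohept-2-ene-1,5-diyl diangelate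
Conditions: [Rh(cod)Cl]2 (5 mol %), Fe(C5H4PPh2)2 (1,1'-bis(diphenylphosphino)ferrocene, 11 mol %), Bu4NI (20 mol %), 10 (3 equiv), Et3N (0.5 equiv), 1,4-dioxane, 80 °C
Reagents that add atoms: none
Why: Proposed new method: rhodium-catalysed anti-SN2' ring opening of an 8-oxabicyclo[3.2.1]oct-6-ene by a carboxylic acid – monovalent rhodium binds the exo face of the alkene and the bridging oxygen and inserts into the allylic bridgehead C1–O bond (the one that leads to attack at the unsubstituted alkene carbon), the allyl-rhodium alkoxide is protonated by 10 and the angelate attacks C9 from the face opposite the metal, so C9–OAng is set trans to the C8–OH and the alkene moves to C10=C1; the closest known reaction is the Lautens rhodium-catalysed ring opening of oxabenzonorbornadienes and 7-oxanorbornenes with carboxylates, not shown for the less strained [3.2.1] oxabicycles (hence iodide additive, excess acid and 80 °C).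

Step 6
Reactants: 13 rac-(1α,4β,5β,6β,7β)-4,6-diallyl-7-hydroxy-2-methylcyclohept-2-ene-1,5-diyl diangelate
Product: 14 rac-(1α,4β,5β,6β,7β)-4,6-diallyl-2-methyl-7-(triethylsilyloxy)cyclohept-2-ene-1,5-diyl diangelate
Conditions: Et3SiOTf, 2,6-lutidine, CH2Cl2, −78 to 0 °C
Reagents that add atoms: triethylsilyl triflate, CC[Si](CC)(CC)OS(=O)(=O)C(F)(F)F
Why: Silyl ether formation on the only free hydroxyl (C8); it keeps this oxygen from re-closing onto C1 in step 8 and from receiving an angelate by acyl migration.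

Step 7
Reactants: 14 rac-(1α,4β,5β,6β,7β)-4,6-diallyl-2-methyl-7-(triethylsilyloxy)cyclohept-2-ene-1,5-diyl diangelate
Product: 15 (1α,2α,3α,4β,5β,6β,7β)-4,6-diallyl-2,3-epoxy-2-methyl-7-(triethylsilyloxy)cycloheptane-1,5-diyl diangelate (epoxide oxygen α, methyl β; single enantiomer)
Conditions: ent-Shi ketone (L-sorbose-derived enantiomer of the fructose ketone, 30 mol %), Oxone (2KHSO5·KHSO4·K2SO4), K2CO3, Bu4NHSO4, aq. Na2B4O7/disodium ethylenediaminetetraacetate (Na2C10H14N2O8) buffer, MeCN–CH2(OMe)2, −10 °C, to ca. 45 % conversion; unreacted ent-14 removed by chromatography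
Reagents that add atoms: potassium peroxymonosulfate, [K+].[O-]S(=O)(=O)OO
Why: Shi asymmetric epoxidation run as a kinetic resolution: the chiral dioxirane oxidises only the electron-rich trisubstituted ring alkene, and only in the enantiomer whose open α-face (C5-allyl, C6-OAng, C7-allyl and C8-OSiEt3 all shield the β-face) is also the enantioface the catalyst prefers, which sets C10/C1 of the epoxide and the absolute configuration.

Step 8
Reactants: 15 (1α,2α,3α,4β,5β,6β,7β)-4,6-diallyl-2,3-epoxy-2-methyl-7-(triethylsilyloxy)cycloheptane-1,5-diyl diangelate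
Product: 16 2β,4β-diallyl-1α-formyl-1β-methyl-5β-(triethylsilyloxy)cyclohexane-3β,6α-diyl diangelate
Conditions: methylaluminium bis(4-bromo-2,6-di-tert-butylphenoxide), MeAl(OAr)2 (2 equiv), CH2Cl2, −78 to −20 °C
Reagents that add atoms: none
Why: Meinwald rearrangement with the bulky Yamamoto aluminium Lewis acid: the epoxide ionises at tertiary C10 while the C1–C5 bond migrates to C10 anti to the leaving oxygen (ring contraction by 1,2-alkyl shift), so C1 becomes the aldehyde, C14 stays β and the formyl group ends α, cis to the C9 ester; the C9 angelate cannot participate because it is syn to the epoxide.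

Step 9
Reactants: 16 2β,4β-diallyl-1α-formyl-1β-methyl-5β-(triethylsilyloxy)cyclohexane-3β,6α-diyl diangelate
Product: 17 2β,4β-diallyl-1β-methyl-1α-[(R)-oxiran-2-yl]-5β-(triethylsilyloxy)cyclohexane-3β,6α-diyl diangelate
Conditions: Me3S+ I−, KN(SiMe3)2, THF, −20 °C; then 16, −20 to 0 °C
Reagents that add atoms: trimethylsulfonium iodide, C[S+](C)C.[I-]
Why: Corey–Chaykovsky epoxidation; Felkin–Anh addition of the ylide anti to the C10–C9 bond (the acyloxy-bearing branch) and past the small methyl group gives the (R)-oxirane at C1.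

Step 10
Reactants: 17 2β,4β-diallyl-1β-methyl-1α-[(R)-oxiran-2-yl]-5β-(triethylsilyloxy)cyclohexane-3β,6α-diyl diangelate
Product: 18 2β,4β-diallyl-5β-hydroxy-1β-methyl-1α-[(R)-oxiran-2-yl]cyclohexane-3β,6α-diyl diangelate
Conditions: Bu4NF, AcOH (1:1), THF, 0 °C to rt
Reagents that add atoms: none
Why: Fluoride desilylation buffered with acetic acid, so that neither angelate migrates to the freed C8 hydroxyl and the oxirane is not opened.

Step 11
Reactants: 18 2β,4β-diallyl-5β-hydroxy-1β-methyl-1α-[(R)-oxiran-2-yl]cyclohexane-3β,6α-diyl diangelate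
Product: 20 lactol aldehyde (cis-fused γ-lactol on C7/C8 as anomer mixture; 2-oxoethyl on C5), via bis-ozonide 19 (not isolated)
Conditions: O3, CH2Cl2, −78 °C (Sudan Red 7B end point); then PPh3, −78 °C to rt
Reagents that add atoms: ozone, [O-][O+]=O
Why: Ozonolysis with reductive work-up cleaves the two terminal alkenes much faster than the electron-poor angelates; the C12 aldehyde is trapped by the cis C8 hydroxyl as a γ-lactol while the C15 aldehyde stays free.

Step 12
Reactants: 20 lactol aldehyde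
Product: 21 bis-methylene lactol aldehyde (C11=C13H2 γ-lactol as anomer mixture; 1-formylvinyl on C5)
Conditions: aq. CH2O (37 %, excess), pyrrolidine (20 mol %), EtCO2H (20 mol %), iPrOH, 45 °C
Reagents that add atoms: formaldehyde, C=O
Why: Organocatalytic α-methylenation of both aldehydes (Mannich condensation with formaldehyde, then β-elimination of the amine; Pihko conditions); the lactol reacts through its open hydroxy aldehyde form.

Step 13
Reactants: 21 bis-methylene lactol aldehyde
Product: 22 CNP0291490.2 (target)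
Conditions: PhI(OAc)2, TEMPO (20 mol %), CH2Cl2, rt
Reagents that add atoms: none
Why: TEMPO/PhI(OAc)2 oxidation converts the allylic lactol into the α-methylene γ-lactone and leaves the conjugated aldehyde untouched in the absence of water.

## Compound list

1 | 3-methylfuran | Cc1ccoc1 | starting material
2 | 1,1,3,3-tetrabromoacetone | O=C(C(Br)Br)C(Br)Br | starting material
3 | rac-2,4-dibromo-6-methyl-8-oxabicyclo[3.2.1]oct-6-en-3-one (bromide epimers) | CC1=C[C@@H]2C(Br)C(=O)C(Br)[C@H]1O2 | intermediate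
4 | rac-6-methyl-8-oxabicyclo[3.2.1]oct-6-en-3-one ((1S,5R) drawn) | CC1=C[C@@H]2CC(=O)C[C@H]1O2 | intermediate
5 | allyl bromide | C=CCBr | starting material
6 | rac-2β-allyl-6-methyl-8-oxabicyclo[3.2.1]oct-6-en-3-one (allyl on future C7, cis to O8) | CC1=C[C@@H]2[C@@H](CC=C)C(=O)C[C@H]1O2 | intermediate
7 | rac-4β-allyl-6-methyl-8-oxabicyclo[3.2.1]oct-6-en-3-one (allyl on future C5, cis to O8) | CC1=C[C@@H]2CC(=O)[C@@H](CC=C)[C@H]1O2 | intermediate
8 | rac-2β,4β-diallyl-6-methyl-8-oxabicyclo[3.2.1]oct-6-en-3-one | CC1=C[C@@H]2[C@@H](CC=C)C(=O)[C@@H](CC=C)[C@H]1O2 | intermediate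
9 | rac-2β,4β-diallyl-6-methyl-8-oxabicyclo[3.2.1]oct-6-en-3β-ol | CC1=C[C@@H]2[C@@H](CC=C)[C@@H](O)[C@@H](CC=C)[C@H]1O2 | intermediate
10 | angelic acid, (Z)-2-methylbut-2-enoic acid | C/C=C(/C)C(=O)O | starting material
11 | angelic 2,4,6-trichlorobenzoic anhydride | C/C=C(/C)C(=O)OC(=O)c1c(Cl)cc(Cl)cc1Cl | intermediate
12 | rac-2β,4β-diallyl-6-methyl-8-oxabicyclo[3.2.1]oct-6-en-3β-yl angelate | CC1=C[C@@H]2[C@@H](CC=C)[C@@H](OC(=O)/C(C)=C\C)[C@@H](CC=C)[C@H]1O2 | intermediate
13 | rac-(1α,4β,5β,6β,7β)-4,6-diallyl-7-hydroxy-2-methylcyclohept-2-ene-1,5-diyl diangelate | CC1=C[C@H](CC=C)[C@H](OC(=O)/C(C)=C\C)[C@H](CC=C)[C@H](O)[C@H]1OC(=O)/C(C)=C\C | intermediate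
14 | rac-(1α,4β,5β,6β,7β)-4,6-diallyl-2-methyl-7-(triethylsilyloxy)cyclohept-2-ene-1,5-diyl diangelate | CC1=C[C@H](CC=C)[C@H](OC(=O)/C(C)=C\C)[C@H](CC=C)[C@H](O[Si](CC)(CC)CC)[C@H]1OC(=O)/C(C)=C\C | intermediate
15 | (1α,2α,3α,4β,5β,6β,7β)-4,6-diallyl-2,3-epoxy-2-methyl-7-(triethylsilyloxy)cycloheptane-1,5-diyl diangelate | C[C@]12O[C@H]1[C@H](CC=C)[C@H](OC(=O)/C(C)=C\C)[C@H](CC=C)[C@H](O[Si](CC)(CC)CC)[C@H]2OC(=O)/C(C)=C\C | intermediate
16 | 2β,4β-diallyl-1α-formyl-1β-methyl-5β-(triethylsilyloxy)cyclohexane-3β,6α-diyl diangelate | O=C[C@@]1(C)[C@H](CC=C)[C@H](OC(=O)/C(C)=C\C)[C@H](CC=C)[C@H](O[Si](CC)(CC)CC)[C@H]1OC(=O)/C(C)=C\C | intermediate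
17 | 2β,4β-diallyl-1β-methyl-1α-[(R)-oxiran-2-yl]-5β-(triethylsilyloxy)cyclohexane-3β,6α-diyl diangelate | C1O[C@@H]1[C@@]1(C)[C@H](CC=C)[C@H](OC(=O)/C(C)=C\C)[C@H](CC=C)[C@H](O[Si](CC)(CC)CC)[C@H]1OC(=O)/C(C)=C\C | intermediate
18 | 2β,4β-diallyl-5β-hydroxy-1β-methyl-1α-[(R)-oxiran-2-yl]cyclohexane-3β,6α-diyl diangelate | C1O[C@@H]1[C@@]1(C)[C@H](CC=C)[C@H](OC(=O)/C(C)=C\C)[C@H](CC=C)[C@H](O)[C@H]1OC(=O)/C(C)=C\C | intermediate
19 | bis-ozonide of 18 (each allyl CH=CH2 as a 1,2,4-trioxolane; ozonide carbons undefined) | C1O[C@@H]1[C@@]1(C)[C@H](CC2OCOO2)[C@H](OC(=O)/C(C)=C\C)[C@H](CC2OCOO2)[C@H](O)[C@H]1OC(=O)/C(C)=C\C | intermediate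
20 | lactol aldehyde (cis-fused C8–O–C12H(OH) γ-lactol, anomer mixture; 2-oxoethyl on C5) | C1O[C@@H]1[C@@]1(C)[C@H](CC=O)[C@H](OC(=O)/C(C)=C\C)[C@@H]2CC(O)O[C@@H]2[C@H]1OC(=O)/C(C)=C\C | intermediate
21 | bis-methylene lactol aldehyde (α-methylene γ-lactol, anomer mixture; 1-formylvinyl on C5) | C1O[C@@H]1[C@@]1(C)[C@H](C(=C)C=O)[C@H](OC(=O)/C(C)=C\C)[C@@H]2C(=C)C(O)O[C@@H]2[C@H]1OC(=O)/C(C)=C\C | intermediate
22 | CNP0291490.2 (6β,9α-diangeloyloxy-1,2-epoxy-15-oxo-elema-3,11(13)-dien-12,8β-olide) | C=C1C(=O)O[C@H]2[C@@H]1[C@@H](OC(=O)/C(C)=C\C)[C@@H](C(=C)C=O)[C@](C)([C@@H]1CO1)[C@@H]2OC(=O)/C(C)=C\C | target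

## Step count and risks

Total step count: 13. Longest linear sequence: 13 steps (1 → 22).

Three steps most likely to fail:

**Step 5 (the new rhodium ring opening).** The [3.2.1] oxabicycle is much less strained than the known substrates, the alkene is trisubstituted, and acyl migration in 13 is possible. Fallback with known chemistry, setting out from 12 and coming back at 14: dye-sensitised photo-oxygenation of 12 (O2, hν, tetraphenylporphyrin; Schenck ene reaction, only the methyl hydrogens are available because the other allylic hydrogens sit at bridgeheads) gives the exo allylic hydroperoxide F1. Ac2O/pyridine (Kornblum–DeLaMare dehydration) gives the exo-methylene ketone F2. Conjugate reduction with [(Ph3P)CuH]6 forms the C9/C10 enolate, which expels the bridging alkoxide (E1cB) to give the ring-opened hydroxy enone F3. Et3SiOTf/2,6-lutidine gives the silyl ether enone F4. NaBH4/CeCl3·7H2O (Luche reduction, hydride anti to the C8 silyl ether) gives the cis allylic alcohol F5. Mitsunobu esterification with 10 (PPh3, diisopropyl azodicarboxylate) inverts C9 and returns to the route at 14.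

**Step 8 (ring contraction).** Hydride shift from C1 (giving the cycloheptanone) or capture of the cation by a neighbouring oxygen may compete with the C5 shift. Fallback setting out from 15 and coming back at 16: 15 is isomerised with diethylaluminium 2,2,6,6-tetramethylpiperidide, Et2Al(NC9H18), in toluene at 0 °C to the exocyclic allylic alcohol F6 by syn proton loss from C14. F6 is then treated with diphenyl phosphate in CH2Cl2 (protio-semipinacol rearrangement): protonation of the methylene carbon regenerates the C10 cation, and the free C1 hydroxyl now drives the C5 shift to the aldehyde 16. In this fallback the face of C10 that receives C5 is set only by conformation (the conformer with the C1 hydroxyl hydrogen-bonded to the α C9 angelate leads to 16), so it is less stereo-reliable than step 8 and a C10 epimer would have to be separated.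

**Step 9 (C1 configuration).** Substrate control in the ylide addition to a neopentyl aldehyde may be low or reversed. Fallback setting out from 16 and coming back at 17: ClCH2Li (ICH2Cl, MeLi·LiBr, THF, −78 °C) adds to 16 to give the chlorohydrin epimers F7. Dess–Martin oxidation gives the chloromethyl ketone F8. (R)-Me-CBS oxazaborolidine with catecholborane (toluene, −78 °C; chosen over BH3·SMe2 so that the allyl groups are not hydroborated) reduces it under reagent control to the (R)-chlorohydrin F9. K2CO3 in MeOH at 0 °C closes the oxirane with retention at C1, giving 17.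

## Further compounds

F1 | step 5 | rac-2β,4β-diallyl-7β-hydroperoxy-6-methylene-8-oxabicyclo[3.2.1]octan-3β-yl angelate | C=C1[C@@H](OO)[C@@H]2[C@@H](CC=C)[C@@H](OC(=O)/C(C)=C\C)[C@@H](CC=C)[C@H]1O2
F2 | step 5 | rac-2β,4β-diallyl-6-methylene-7-oxo-8-oxabicyclo[3.2.1]octan-3β-yl angelate | C=C1C(=O)[C@@H]2[C@@H](CC=C)[C@@H](OC(=O)/C(C)=C\C)[C@@H](CC=C)[C@H]1O2
F3 | step 5 | rac-(1β,2β,3β,7β)-2,7-diallyl-3-hydroxy-5-methyl-4-oxocyclohept-5-en-1-yl angelate (hydroxy enone, C9 ketone, C8–OH) | CC1=C[C@H](CC=C)[C@H](OC(=O)/C(C)=C\C)[C@H](CC=C)[C@H](O)C1=O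
F4 | step 5 | triethylsilyl ether of F3 | CC1=C[C@H](CC=C)[C@H](OC(=O)/C(C)=C\C)[C@H](CC=C)[C@H](O[Si](CC)(CC)CC)C1=O
F5 | step 5 | rac-cis allylic alcohol (C9–OH β, cis to C8–OSiEt3), C9 epimer of the alcohol corresponding to 14 | CC1=C[C@H](CC=C)[C@H](OC(=O)/C(C)=C\C)[C@H](CC=C)[C@H](O[Si](CC)(CC)CC)[C@@H]1O
F6 | step 8 | (1α,3α,4β,5β,6β,7β)-4,6-diallyl-3-hydroxy-2-methylene-7-(triethylsilyloxy)cycloheptane-1,5-diyl diangelate | C=C1[C@@H](O)[C@H](CC=C)[C@H](OC(=O)/C(C)=C\C)[C@H](CC=C)[C@H](O[Si](CC)(CC)CC)[C@H]1OC(=O)/C(C)=C\C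
F7 | step 9 | 1α-(2-chloro-1-hydroxyethyl) analogue of 16 (both C1 epimers) | ClCC(O)[C@@]1(C)[C@H](CC=C)[C@H](OC(=O)/C(C)=C\C)[C@H](CC=C)[C@H](O[Si](CC)(CC)CC)[C@H]1OC(=O)/C(C)=C\C
F8 | step 9 | 1α-(chloroacetyl) analogue of 16 | ClCC(=O)[C@@]1(C)[C@H](CC=C)[C@H](OC(=O)/C(C)=C\C)[C@H](CC=C)[C@H](O[Si](CC)(CC)CC)[C@H]1OC(=O)/C(C)=C\C
F9 | step 9 | 1α-[(R)-2-chloro-1-hydroxyethyl] analogue of 16 | ClC[C@H](O)[C@@]1(C)[C@H](CC=C)[C@H](OC(=O)/C(C)=C\C)[C@H](CC=C)[C@H](O[Si](CC)(CC)CC)[C@H]1OC(=O)/C(C)=C\C
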